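**Plan**

- Retrosynthesis: the butenolide (ring A: O1, carbonyl C2, methyl-bearing C3, carboxyl-bearing C4, stereocentre C5) is opened in one cut of three bonds, C2–C3, C2–O1 and C4–CO2H. This removes two molecules of CO and leaves an (E)-2,3-dibromoallylic alcohol. Its two C–Br bonds go back to an alkyne and Br2, and the carbinol–alkyne bond to an aldehyde and a propynyl Grignard reagent.
- Enabling feature: on the C3=C4 double bond of ring A, the ring carbonyl C2 (on C3) and the carboxyl carbon (on C4) are both carbonyl carbons and are trans to each other. This is the relationship that anti addition of Br2 gives to two bromines on an alkyne, and it leaves C2 cis to C5 so that it can close onto the C5 oxygen.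
- Forward: the C14 chain comes from 1,14-tetradecanediol (monoacetate, then aldehyde), the three-carbon unit is joined by Grignard addition, and the alcohol is oxidised to the ynone, reduced enantioselectively and brominated. The only ring is closed in the last step, in which both carbonyl carbons come from CO.
- Stereochemistry: the single stereocentre (C5, R) is set by Noyori asymmetric transfer hydrogenation of the ynone with the (R,R)-TsDPEN ruthenium catalyst, and its C–O bond is never broken afterwards. The alkene geometry needed for ring closure comes from the stereospecific anti bromination.

Key step: step 7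

Remark: open-chain compounds are numbered from the acetoxy-bearing carbon (C1), so C14, C15 and C16 of the chain become C5, C4 and C3 of ring A. The facial sense of the ruthenium catalyst is assumed to follow the usual pattern for alkynyl ketones, with the alkynyl group in the place of an aryl group.

**Route**

Step 1
Reactants: 1 1,14-tetradecanediol
Product: 2 14-hydroxytetradecyl acetate
Conditions: Ac2O (1.0 equiv), pyridine, DMAP (cat.), THF, rt; chromatography, diol recycled
Reagents that add atoms: acetic anhydride, CC(=O)OC(C)=O
Why: Nucleophilic acyl substitution (DMAP-catalysed acetylation) with one equivalent of anhydride should give the monoacetate as the main component of a statistical mixture, from which it is separated by chromatography while recovered diol is recycled.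

Step 2
Reactants: 2 14-hydroxytetradecyl acetate
Product: 3 14-oxotetradecyl acetate
Conditions: TEMPO (10 mol %), PhI(OAc)2 (1.1 equiv), CH2Cl2, rt
Reagents that add atoms: none
Why: TEMPO-catalysed oxidation with PhI(OAc)2 as terminal oxidant (oxoammonium oxidation of a primary alcohol) should stop at the aldehyde in dry CH2Cl2 and does not affect the acetate.

Step 3
Reactants: 3 14-oxotetradecyl acetate; 4 1-propynylmagnesium bromide
Product: 5 racemic 14-hydroxyheptadec-15-yn-1-yl acetate
Conditions: 4 (1.1 equiv, 0.5 M in THF), THF, −78 °C to −20 °C; aq. NH4Cl
Reagents that add atoms: none
Why: Grignard addition of an alkynylmagnesium halide to the aldehyde carbonyl, which at low temperature is far more electrophilic than the acetate, should give the secondary propargylic alcohol as the racemate, the configuration being fixed later.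

Step 4
Reactants: 5 racemic 14-hydroxyheptadec-15-yn-1-yl acetate
Product: 6 14-oxoheptadec-15-yn-1-yl acetate
Conditions: Dess–Martin periodinane (1.2 equiv), CH2Cl2, 0 °C to rt
Reagents that add atoms: none
Why: Dess–Martin oxidation of the secondary propargylic alcohol under neutral conditions should give the conjugated ynone without touching the acetate or the alkyne, and it erases the unselective carbinol centre.

Step 5
Reactants: 6 14-oxoheptadec-15-yn-1-yl acetate
Product: 7 (14R)-14-hydroxyheptadec-15-yn-1-yl acetate
Conditions: Ru[(R,R)-TsNCH(Ph)CH(Ph)NH](p-cymene) (1 mol %), iPrOH, rt
Reagents that add atoms: none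
Why: Noyori asymmetric transfer hydrogenation, in which the alkynyl group takes the place usually held by an aryl group in the six-membered hydride and proton transfer from the ruthenium hydride amine complex, should deliver hydride to the Si face of the ketone with the (R,R) ligand and so set the R carbinol, while the base-free amido complex spares the acetate and avoids conjugate addition to the ynone.

Step 6
Reactants: 7 (14R)-14-hydroxyheptadec-15-yn-1-yl acetate
Product: 8 (14R,15E)-15,16-dibromo-14-hydroxyheptadec-15-en-1-yl acetate
Conditions: Br2 (1.05 equiv), CH2Cl2, −78 °C to 0 °C, dark
Reagents that add atoms: bromine, BrBr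
Why: Electrophilic anti addition of Br2 to the dialkyl-substituted alkyne through a bridged bromonium ion opened by bromide from the opposite side should give the E dibromide, in which the C16 bromine is cis to the carbinol carbon C14, and the stereocentre takes no part.

Step 7
Reactants: 8 (14R,15E)-15,16-dibromo-14-hydroxyheptadec-15-en-1-yl acetate; 9 carbon monoxide
Product: 11 (2R)-2-(13-acetoxytridecyl)-4-methyl-5-oxo-2,5-dihydrofuran-3-carboxylic acid, via bromobutenolide 10 (not isolated)
Conditions: Pd(OAc)2 (5 mol %), dppp (6 mol %), CO (10 bar), iPr2NEt (3.5 equiv), 1,4-dioxane/H2O 10:1, 70 °C; then 1 M HCl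
Reagents that add atoms: carbon monoxide (second molecule, which becomes the C4 carboxyl carbon), [C-]#[O+]; water, O
Why: Proposed new method: two molecules of CO are taken up in turn; zerovalent palladium, formed from Pd(OAc)2 and dppp under CO, should insert first into the less hindered C16–Br bond with retention of alkene geometry, insertion of the first CO then gives an acyl complex of divalent palladium that sits cis to C14 and is captured by the C14 hydroxyl to close ring A as bromobutenolide 10 (C2–C3 and C2–O1 formed), after which the C4–Br bond of 10, now that of a β-bromo enoate, adds to zerovalent palladium, the second CO inserts and the resulting acyl complex is captured by water to give the C4 carboxylic acid of 11. The closest known reaction types are the palladium-catalysed cyclocarbonylation of (Z)-3-haloallylic alcohols to butenolides and the hydroxycarbonylation of vinyl bromides, whose combination in one flask on a vicinal dibromoalkene is not established. Ring A closes by 5-exo-trig acyl substitution of the C5 oxygen at the acylpalladium carbon, and if the two insertions occur in the opposite order the C3 acyl group still meets the cis hydroxyl, so both sequences converge on 11. No stereocentre is formed: C5 should keep the R configuration because its C–O bond stays intact and the amine should be too weak to remove the C5 hydrogen of 10 or of the carboxylate of 11. The selectivity needed is carbonylation in preference to β-bromide elimination from the β-bromovinylpalladium species (which would return alkyne 7), and it should be secured by the CO pressure, the chelating diphosphine and the trans relationship of palladium and the remaining bromine fixed by the anti bromination; the hindered base iPr2NEt and the small amount of water are chosen so that the primary acetate and C4 of 10 are not attacked.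

**Compound list**

1 | 1,14-tetradecanediol | OCCCCCCCCCCCCCCO | starting material
2 | 14-hydroxytetradecyl acetate | CC(=O)OCCCCCCCCCCCCCCO | intermediate
3 | 14-oxotetradecyl acetate | CC(=O)OCCCCCCCCCCCCCC=O | intermediate
4 | 1-propynylmagnesium bromide | CC#C[Mg]Br | starting material
5 | racemic 14-hydroxyheptadec-15-yn-1-yl acetate | CC(=O)OCCCCCCCCCCCCCC(O)C#CC | intermediate
6 | 14-oxoheptadec-15-yn-1-yl acetate | CC(=O)OCCCCCCCCCCCCCC(=O)C#CC | intermediate
7 | (14R)-14-hydroxyheptadec-15-yn-1-yl acetate | CC(=O)OCCCCCCCCCCCCC[C@@H](O)C#CC | intermediate
8 | (14R,15E)-15,16-dibromo-14-hydroxyheptadec-15-en-1-yl acetate | CC(=O)OCCCCCCCCCCCCC[C@@H](O)/C(Br)=C(/C)Br | intermediate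
9 | carbon monoxide | [C-]#[O+] | starting material
10 | 13-[(2R)-3-bromo-4-methyl-5-oxo-2,5-dihydrofuran-2-yl]tridecyl acetate | CC(=O)OCCCCCCCCCCCCC[C@H]1OC(=O)C(C)=C1Br | intermediate
11 | (2R)-2-(13-acetoxytridecyl)-4-methyl-5-oxo-2,5-dihydrofuran-3-carboxylic acid | CC(=O)OCCCCCCCCCCCCC[C@H]1OC(=O)C(C)=C1C(=O)O | target

**Count and risks**

Total step count: 7. Longest linear sequence: 7 steps (from 1 to 11).

Steps most likely to fail:

Step 7 (proposed new method). After the first oxidative addition, the β-bromovinylpalladium species may expel bromide faster than it takes up CO, so that the dibromide is debrominated back to the alkyne. The second carbonylation may also stall, or the acetate may be partly hydrolysed in the aqueous amine medium. The fallback uses known reaction types only and avoids the vicinal dibromide. It sets out from ynone 6 and comes back to the route at bromobutenolide 10, which is then isolated and carried to 11. Ynone 6 is reduced with the enantiomeric catalyst Ru[(S,S)-TsNCH(Ph)CH(Ph)NH](p-cymene) in iPrOH to (S)-14-hydroxyheptadec-15-yn-1-yl acetate F1, which is converted with MsCl and Et3N in CH2Cl2 at −40 °C into (S)-14-(methanesulfonyloxy)heptadec-15-yn-1-yl acetate F2. Carbonylation of F2 with Pd(PPh3)4 under CO (1 bar) in THF/H2O at rt should give (aR)-17-acetoxy-2-methylheptadeca-2,3-dienoic acid F3 by anti SN2' oxidative addition to an allenylpalladium complex, CO insertion with retention and hydrolysis. CuBr2 in acetone/H2O then effects bromolactonisation of F3 to 10. The carboxyl oxygen can only reach the allene terminus from its own side, so the axial chirality should be translated into the R configuration at C5; this is a net inversion relative to F1, which is why the S alcohol is used. A single hydroxycarbonylation of 10 (Pd(OAc)2, dppp, CO, iPr2NEt, 1,4-dioxane/H2O, 70 °C), an ordinary carbonylation of a β-bromo enoate, gives 11.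

Step 6. Bromine may oxidise the free secondary carbinol, and the HBr released may add to the alkyne or scramble the alkene geometry, so that part of the material loses the cis relationship between the C16 bromine and C14 on which ring closure depends. The fallback is a protecting-group detour that sets out from 7 and comes back at 8. Alcohol 7 is silylated (TBSCl, imidazole, DMF) to (14R)-14-(tert-butyldimethylsilyloxy)heptadec-15-yn-1-yl acetate F4, which is brominated with pyridinium tribromide in CH2Cl2 at 0 °C, a buffered bromine source, to (14R,15E)-15,16-dibromo-14-(tert-butyldimethylsilyloxy)heptadec-15-en-1-yl acetate F5. The silyl ether of F5 is removed with HF·pyridine in THF, which leaves the acetate alone, to give 8.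

Step 3. The Grignard reagent may attack the acetate carbonyl, or the acetyl group may be transferred to the new magnesium alkoxide, so that the protecting group is lost or migrates. The fallback builds the ynone without an organomagnesium reagent and without the racemic alcohol. It sets out from 2 and comes back at 6, bypassing steps 2 to 4. Alcohol 2 is oxidised with TEMPO (cat.) and PhI(OAc)2 (2.2 equiv) in MeCN/H2O to 14-acetoxytetradecanoic acid F6, which is converted with (COCl)2 and DMF (cat.) in CH2Cl2 into 14-chloro-14-oxotetradecyl acetate F7. Friedel–Crafts-type ipso acylation of 1-(trimethylsilyl)propyne with F7 and AlCl3 in CH2Cl2 at 0 °C gives ynone 6.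

Further compounds
F1 | step 7 | (S)-14-hydroxyheptadec-15-yn-1-yl acetate | CC(=O)OCCCCCCCCCCCCC[C@H](O)C#CC
F2 | step 7 | (S)-14-(methanesulfonyloxy)heptadec-15-yn-1-yl acetate | CC(=O)OCCCCCCCCCCCCC[C@H](OS(C)(=O)=O)C#CC
F3 | step 7 | (aR)-17-acetoxy-2-methylheptadeca-2,3-dienoic acid | CC(=O)OCCCCCCCCCCCCCC([H])=[C@]=C(C)C(=O)O
F4 | step 6 | (14R)-14-(tert-butyldimethylsilyloxy)heptadec-15-yn-1-yl acetate | CC(=O)OCCCCCCCCCCCCC[C@@H](O[Si](C)(C)C(C)(C)C)C#CC
F5 | step 6 | (14R,15E)-15,16-dibromo-14-(tert-butyldimethylsilyloxy)heptadec-15-en-1-yl acetate | CC(=O)OCCCCCCCCCCCCC[C@@H](O[Si](C)(C)C(C)(C)C)/C(Br)=C(/C)Br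
F6 | step 3 | 14-acetoxytetradecanoic acid | CC(=O)OCCCCCCCCCCCCCC(=O)O
F7 | step 3 | 14-chloro-14-oxotetradecyl acetate | CC(=O)OCCCCCCCCCCCCCC(=O)Cl
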